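The plan depends on opening the oxolane that bears ring B (C7–O–C9'–C8'–C8), in which the ring oxygen lies between the benzylic C7–H and the C9' methylene. Removing that oxygen leads back to a cis-fused 2-arylcyclobutanone. In the forward sense one Baeyer–Villiger oxidation puts the oxygen between C9' and C7, forms both C–O bonds, widens the four-membered ring to the γ-lactone and keeps the C7 configuration. The precursor is an enantiopure 3-oxabicyclo[3.2.0]heptan-6-one with the silylated syringyl ring exo on C7' and the benzylated guaiacyl ring B exo on C7, so all four core stereocentres are in place beforehand. Lactone reduction and an auxiliary-controlled anti-aldol then complete the erythro side chain.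

Key step: step 8

Remark on the chemistry: lignan numbering is used (C7–C9 on the ring B side, C7'–C9' on the syringyl ring S side, C7''–C9'' in the side chain, ring A the terminal guaiacyl ring). The target reads (7R,8S,7'R,8'S,7''R,8''S), the key-step ketone and lactone carry the same sense at C7, C8, C7' and C8', and the erythro pair (7''R,8''S) is the anti relationship of an aldol product drawn in zigzag form.

Step 1
Reactants: 1 methyl syringate (methyl 4-hydroxy-3,5-dimethoxybenzoate)
Product: 2 methyl 3,5-dimethoxy-4-(triisopropylsilyloxy)benzoate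
Conditions: i-Pr3SiCl, imidazole, DMF, 40 °C
Reagents that add atoms: triisopropylsilyl chloride, CC(C)[Si](Cl)(C(C)C)C(C)C
Why: Imidazole-promoted O-silylation of a phenol: the triisopropylsilyl ether should resist the enolate, hydride, triflic anhydride, palladium, peracid and Lewis acid steps that follow, is orthogonal to the benzyl ether of ring B, and leaves with fluoride at the very end.

Step 2
Reactants: 2 methyl 3,5-dimethoxy-4-(triisopropylsilyloxy)benzoate; 3 N-acetylpyrrolidine
Product: 5 1-[3,5-dimethoxy-4-(triisopropylsilyloxy)phenyl]-3-(pyrrolidin-1-yl)propane-1,3-dione, via lithium enolate of N-acetylpyrrolidine 4 (not isolated)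
Conditions: 3, LDA, THF, −78 °C; then 2, −78 → 0 °C; aq NH4Cl
Reagents that add atoms: none
Why: Crossed Claisen condensation: the benzoate has no α-hydrogen and can only be the acceptor, the acidic β-keto amide is held as its lithium salt until the quench (which blocks a second addition), and the ketone oxidation level is reached directly without an aldol/oxidation detour.

Step 3
Reactants: 5 1-[3,5-dimethoxy-4-(triisopropylsilyloxy)phenyl]-3-(pyrrolidin-1-yl)propane-1,3-dione
Product: 6 (3R)-3-[3,5-dimethoxy-4-(triisopropylsilyloxy)phenyl]-3-hydroxy-1-(pyrrolidin-1-yl)propan-1-one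
Conditions: RuCl[(R,R)-TsDPEN](p-cymene) (1 mol %), HCO2H–Et3N (5:2), CH2Cl2, 30 °C
Reagents that add atoms: none
Why: Noyori–Ikariya asymmetric transfer hydrogenation, established for aryl ketones and β-keto amides: hydride and proton pass from Ru–H/N–H in a six-membered transition state, and the CH/π contact between the substrate aryl ring and the cymene ligand makes the (R,R)-catalyst attack one face, which sets C7' as R.

Step 4
Reactants: 6 (3R)-3-[3,5-dimethoxy-4-(triisopropylsilyloxy)phenyl]-3-hydroxy-1-(pyrrolidin-1-yl)propan-1-one; 7 allyl bromide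
Product: 8 (3R)-3-(allyloxy)-3-[3,5-dimethoxy-4-(triisopropylsilyloxy)phenyl]-1-(pyrrolidin-1-yl)propan-1-one
Conditions: NaH, Bu4NI (cat.), THF–DMF, 0 °C → rt
Reagents that add atoms: none
Why: Williamson ether synthesis: the sodium alkoxide is captured quickly by the reactive allylic halide, while the weakly acidic α-hydrogens of the tertiary amide keep retro-aldol cleavage and elimination slow at this temperature, so C7' should be preserved.

Step 5
Reactants: 8 (3R)-3-(allyloxy)-3-[3,5-dimethoxy-4-(triisopropylsilyloxy)phenyl]-1-(pyrrolidin-1-yl)propan-1-one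
Product: 11 (1S,4R,5R)-4-[3,5-dimethoxy-4-(triisopropylsilyloxy)phenyl]-3-oxabicyclo[3.2.0]heptan-6-one (aryl exo), via keteniminium triflate 9 (not isolated), via cyclobutaniminium triflate 10 (not isolated)
Conditions: Tf2O, 2,4,6-collidine, ClCH2CH2Cl, 0 → 80 °C; then H2O, 80 °C
Reagents that add atoms: water, O
Why: Electrophilic amide activation, intramolecular keteniminium–alkene (2+2) cycloaddition and iminium hydrolysis: in 9 the electrophilic carbon C9' bonds to the terminal alkene carbon C7 while C8' bonds to C8 (the fused mode expected for a three-atom tether and a monosubstituted alkene), the small rings allow only a cis junction, and the aryl group on C7' takes the convex face of the folding tether, which sets C8' and C8 relative to C7'.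

Step 6
Reactants: 12 4-bromo-2-methoxyphenol
Product: 13 1-(benzyloxy)-4-bromo-2-methoxybenzene
Conditions: BnBr, K2CO3, acetone, reflux
Reagents that add atoms: benzyl bromide, BrCc1ccccc1
Why: Williamson ether synthesis: the benzyl ether keeps ring B electron-rich, as the key step requires, tolerates base, peracid and hydride, and can later be removed without touching the silyl ether.

Step 7
Reactants: 11 (1S,4R,5R)-4-[3,5-dimethoxy-4-(triisopropylsilyloxy)phenyl]-3-oxabicyclo[3.2.0]heptan-6-one; 13 1-(benzyloxy)-4-bromo-2-methoxybenzene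
Product: 14 (1S,4R,5R,7R)-7-[4-(benzyloxy)-3-methoxyphenyl]-4-[3,5-dimethoxy-4-(triisopropylsilyloxy)phenyl]-3-oxabicyclo[3.2.0]heptan-6-one (both aryl groups exo)
Conditions: Pd(OAc)2 (5 mol %), 2-dicyclohexylphosphino-2'-methylbiphenyl (10 mol %), K3PO4, toluene, 80 °C
Reagents that add atoms: none
Why: Buchwald–Hartwig–Miura ketone α-arylation: 13 adds oxidatively to zerovalent palladium, the enolate binds through the only unhindered α-position C7 (the other, C8', is a ring-fusion carbon), reductive elimination forms the C7–aryl bond, and because C7–H remains acidic the mild base equilibrates the new stereocentre to the less crowded exo position.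

Step 8
Reactants: 14 (1S,4R,5R,7R)-7-[4-(benzyloxy)-3-methoxyphenyl]-4-[3,5-dimethoxy-4-(triisopropylsilyloxy)phenyl]-3-oxabicyclo[3.2.0]heptan-6-one
Product: 16 (1S,2R,5R,6R)-2-[4-(benzyloxy)-3-methoxyphenyl]-6-[3,5-dimethoxy-4-(triisopropylsilyloxy)phenyl]-3,7-dioxabicyclo[3.3.0]octan-4-one (both aryl groups exo, carbonyl at C9'), via Criegee adduct 15 (not isolated)
Conditions: mCPBA, NaHCO3, CH2Cl2, 0 °C
Reagents that add atoms: 3-chloroperbenzoic acid, O=C(OO)c1cccc(Cl)c1
Why: The peracid adds to the strained carbonyl C9' to give adduct 15, and the C7–C9' bond then shifts onto the peroxide oxygen as 3-chlorobenzoate departs, which is a Baeyer–Villiger oxidation of the kind well documented for fused cyclobutanones giving γ-lactones. Mode of ring formation: the existing four-membered ring is expanded by one atom, both ring-fusion bonds stay intact throughout, and the cis junction is therefore kept. No stereocentre is created, and C7 moves with retention, so its aryl group stays on the convex face. The selectivity needed is migration of C7 rather than C8': C7 is benzylic and its para-benzyloxy ring stabilises the positive charge that builds up during the shift, whereas C8' is slowed by the electron-withdrawing C7'–O bond next to it. Release of ring strain lets the oxidation run at 0 °C under bicarbonate buffer, which should leave the electron-rich arenes, the silyl ether and the epimerisable C7–H untouched.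

Step 9
Reactants: 16 (1S,2R,5R,6R)-2-[4-(benzyloxy)-3-methoxyphenyl]-6-[3,5-dimethoxy-4-(triisopropylsilyloxy)phenyl]-3,7-dioxabicyclo[3.3.0]octan-4-one
Product: 17 lactol of 16, 2-[4-(benzyloxy)-3-methoxyphenyl]-6-[3,5-dimethoxy-4-(triisopropylsilyloxy)phenyl]-3,7-dioxabicyclo[3.3.0]octan-4-ol (both anomers at C9')
Conditions: i-Bu2AlH, CH2Cl2, −78 °C; aq Rochelle salt
Reagents that add atoms: none
Why: Partial reduction of a lactone: the tetrahedral aluminium alkoxide persists at −78 °C so that reduction should stop at the lactol, and the new anomeric centre is irrelevant because the next step removes it.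

Step 10
Reactants: 17 lactol of 16
Product: 19 (1S,2R,5S,6R)-2-[4-(benzyloxy)-3-methoxyphenyl]-6-[3,5-dimethoxy-4-(triisopropylsilyloxy)phenyl]-3,7-dioxabicyclo[3.3.0]octane (7R,8S,7'R,8'S), via oxocarbenium ion 18 (not isolated)
Conditions: Et3SiH, BF3·OEt2, CH2Cl2, −78 → −40 °C
Reagents that add atoms: none
Why: Ionic hydrogenation of a lactol (Lewis acid/silane deoxygenation), a standard way to close out furofuran syntheses: the anomeric C9'–OH ionises far more readily than the benzylic ring ethers at low temperature, and hydride from the silane quenches 18 to the C9' methylene without touching a stereocentre.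

Step 11
Reactants: 19 (1S,2R,5S,6R)-2-[4-(benzyloxy)-3-methoxyphenyl]-6-[3,5-dimethoxy-4-(triisopropylsilyloxy)phenyl]-3,7-dioxabicyclo[3.3.0]octane
Product: 20 4-{(1S,2R,5S,6R)-6-[3,5-dimethoxy-4-(triisopropylsilyloxy)phenyl]-3,7-dioxabicyclo[3.3.0]octan-2-yl}-2-methoxyphenol (free ring B phenol)
Conditions: H2 (1 atm), Pd/C, EtOAc, rt
Reagents that add atoms: none
Why: Catalytic hydrogenolysis: the aryl benzyl ether is cleaved much faster than the hindered ring C–O bonds of a furofuran under one atmosphere in a neutral solvent, as used routinely for phenolic furofuran lignans, and silicon is unaffected.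

Step 12
Reactants: 21 (S)-4-benzyl-2-oxazolidinone; 22 bromoacetyl bromide
Product: 24 (4S)-4-benzyl-3-(bromoacetyl)oxazolidin-2-one, via N-lithio oxazolidinone 23 (not isolated)
Conditions: n-BuLi, THF, −78 °C; then 22
Reagents that add atoms: none
Why: N-acylation of a lithiated oxazolidinone: the acyl bromide reacts far faster than the alkyl bromide at −78 °C, so the α-bromo imide should form cleanly.

Step 13
Reactants: 20 free ring B phenol; 24 (4S)-4-benzyl-3-(bromoacetyl)oxazolidin-2-one
Product: 25 (4S)-4-benzyl-3-(aryloxyacetyl)oxazolidin-2-one whose aryloxy group is the ring B oxygen of 20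
Conditions: K2CO3, MeCN, rt
Reagents that add atoms: none
Why: Williamson ether synthesis on an activated α-halo carbonyl compound: the phenoxide displaces bromide by SN2 at room temperature, mild enough for the imide, and the acyl auxiliary is attached in one operation instead of an ester/acid/imide sequence.

Step 14
Reactants: 26 vanillin
Product: 27 3-methoxy-4-(triisopropylsilyloxy)benzaldehyde
Conditions: i-Pr3SiCl, imidazole, CH2Cl2, rt
Reagents that add atoms: triisopropylsilyl chloride, CC(C)[Si](Cl)(C(C)C)C(C)C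
Why: Imidazole-promoted O-silylation: giving ring A the same protecting group as ring S allows one fluoride treatment at the end and avoids a late hydrogenolysis next to the benzylic alcohol.

Step 15
Reactants: 25 ring B aryloxyacetyl imide; 27 3-methoxy-4-(triisopropylsilyloxy)benzaldehyde
Product: 28 (4S)-4-benzyl-3-[(2R,3R)-2-(ring B aryloxy)-3-[3-methoxy-4-(triisopropylsilyloxy)phenyl]-3-(trimethylsilyloxy)propanoyl]oxazolidin-2-one (anti)
Conditions: MgCl2 (20 mol %), Et3N, Me3SiCl, EtOAc, rt
Reagents that add atoms: chlorotrimethylsilane, C[Si](C)(C)Cl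
Why: Magnesium halide-catalysed direct anti-aldol of an N-acyloxazolidinone with a non-enolisable aromatic aldehyde: MgCl2/Et3N form the chelated Z-enolate (its geometry reinforced by the aryloxy oxygen), the aldehyde approaches the face away from the benzyl group of the (S)-auxiliary, which sets C8'', the anti sense typical of this catalyst system sets C7'', silylation of the magnesium aldolate makes the addition irreversible, and any minor isomer can be removed by chromatography while the auxiliary is still attached.

Step 16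
Reactants: 28 anti-aldol imide
Product: 29 target protected as the ring A and ring S triisopropylsilyl ethers and the C7'' trimethylsilyl ether (7''R,8''S)
Conditions: LiBH4, THF, 0 °C
Reagents that add atoms: none
Why: Reductive removal of the oxazolidinone auxiliary: borohydride attacks the more electrophilic exocyclic imide carbonyl and carries it down to the C9'' primary alcohol, while the silyl group on O7'' blocks retro-aldol cleavage (partial loss or shift of that group would be harmless, since the next step removes it).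

Step 17
Reactants: 29 trisilylated target
Product: 30 target
Conditions: Bu4NF, AcOH, THF, 0 °C → rt
Reagents that add atoms: none
Why: Fluoride-induced desilylation: all three Si–O bonds are cleaved in one operation, and the acetic acid buffer keeps the liberated para-hydroxybenzyl alcohol from forming a quinone methide, so no stereocentre should be disturbed.

Compound list
1 | methyl syringate | COC(=O)c1cc(OC)c(O)c(OC)c1 | starting material
2 | methyl 3,5-dimethoxy-4-(triisopropylsilyloxy)benzoate | COC(=O)c1cc(OC)c(O[Si](C(C)C)(C(C)C)C(C)C)c(OC)c1 | intermediate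
3 | N-acetylpyrrolidine | CC(=O)N1CCCC1 | starting material
4 | lithium enolate of N-acetylpyrrolidine (not isolated) | C=C(O[Li])N1CCCC1 | intermediate
5 | 1-[3,5-dimethoxy-4-(triisopropylsilyloxy)phenyl]-3-(pyrrolidin-1-yl)propane-1,3-dione | O=C(CC(=O)N1CCCC1)c1cc(OC)c(O[Si](C(C)C)(C(C)C)C(C)C)c(OC)c1 | intermediate
6 | (3R)-3-[3,5-dimethoxy-4-(triisopropylsilyloxy)phenyl]-3-hydroxy-1-(pyrrolidin-1-yl)propan-1-one | O=C(C[C@@H](O)c1cc(OC)c(O[Si](C(C)C)(C(C)C)C(C)C)c(OC)c1)N1CCCC1 | intermediate
7 | allyl bromide | C=CCBr | starting material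
8 | (3R)-3-(allyloxy)-3-[3,5-dimethoxy-4-(triisopropylsilyloxy)phenyl]-1-(pyrrolidin-1-yl)propan-1-one | O=C(C[C@@H](OCC=C)c1cc(OC)c(O[Si](C(C)C)(C(C)C)C(C)C)c(OC)c1)N1CCCC1 | intermediate
9 | keteniminium triflate from 8 (not isolated) | C=CCO[C@H](C=C=[N+]1CCCC1)c1cc(OC)c(O[Si](C(C)C)(C(C)C)C(C)C)c(OC)c1.[O-]S(=O)(=O)C(F)(F)F | intermediate
10 | cyclobutaniminium triflate, pyrrolidinium form of 11 (not isolated) | C1C(=[N+]3CCCC3)[C@@H]2[C@H]1CO[C@H]2c1cc(OC)c(O[Si](C(C)C)(C(C)C)C(C)C)c(OC)c1.[O-]S(=O)(=O)C(F)(F)F | intermediate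
11 | (1S,4R,5R)-4-[3,5-dimethoxy-4-(triisopropylsilyloxy)phenyl]-3-oxabicyclo[3.2.0]heptan-6-one | C1C(=O)[C@@H]2[C@H]1CO[C@H]2c1cc(OC)c(O[Si](C(C)C)(C(C)C)C(C)C)c(OC)c1 | intermediate
12 | 4-bromo-2-methoxyphenol | COc1cc(Br)ccc1O | starting material
13 | 1-(benzyloxy)-4-bromo-2-methoxybenzene | COc1cc(Br)ccc1OCc1ccccc1 | intermediate
14 | (1S,4R,5R,7R)-7-[4-(benzyloxy)-3-methoxyphenyl]-4-[3,5-dimethoxy-4-(triisopropylsilyloxy)phenyl]-3-oxabicyclo[3.2.0]heptan-6-one | COc1cc([C@@H]2C(=O)[C@@H]3[C@H]2CO[C@H]3c2cc(OC)c(O[Si](C(C)C)(C(C)C)C(C)C)c(OC)c2)ccc1OCc1ccccc1 | intermediate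
15 | Criegee adduct of 14 and 3-chloroperbenzoic acid (not isolated) | COc1cc([C@@H]2C(O)(OOC(=O)c4cccc(Cl)c4)[C@@H]3[C@H]2CO[C@H]3c2cc(OC)c(O[Si](C(C)C)(C(C)C)C(C)C)c(OC)c2)ccc1OCc1ccccc1 | intermediate
16 | (1S,2R,5R,6R)-2-[4-(benzyloxy)-3-methoxyphenyl]-6-[3,5-dimethoxy-4-(triisopropylsilyloxy)phenyl]-3,7-dioxabicyclo[3.3.0]octan-4-one | COc1cc([C@@H]2OC(=O)[C@@H]3[C@H]2CO[C@H]3c2cc(OC)c(O[Si](C(C)C)(C(C)C)C(C)C)c(OC)c2)ccc1OCc1ccccc1 | intermediate
17 | lactol of 16 (both anomers) | COc1cc([C@@H]2OC(O)[C@@H]3[C@H]2CO[C@H]3c2cc(OC)c(O[Si](C(C)C)(C(C)C)C(C)C)c(OC)c2)ccc1OCc1ccccc1 | intermediate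
18 | oxocarbenium hydroxytrifluoroborate from 17 (not isolated) | COc1cc([C@@H]2[O+]=C[C@@H]3[C@H]2CO[C@H]3c2cc(OC)c(O[Si](C(C)C)(C(C)C)C(C)C)c(OC)c2)ccc1OCc1ccccc1.O[B-](F)(F)F | intermediate
19 | (1S,2R,5S,6R)-2-[4-(benzyloxy)-3-methoxyphenyl]-6-[3,5-dimethoxy-4-(triisopropylsilyloxy)phenyl]-3,7-dioxabicyclo[3.3.0]octane | COc1cc([C@@H]2OC[C@@H]3[C@H]2CO[C@H]3c2cc(OC)c(O[Si](C(C)C)(C(C)C)C(C)C)c(OC)c2)ccc1OCc1ccccc1 | intermediate
20 | 4-{(1S,2R,5S,6R)-6-[3,5-dimethoxy-4-(triisopropylsilyloxy)phenyl]-3,7-dioxabicyclo[3.3.0]octan-2-yl}-2-methoxyphenol | COc1cc([C@@H]2OC[C@@H]3[C@H]2CO[C@H]3c2cc(OC)c(O[Si](C(C)C)(C(C)C)C(C)C)c(OC)c2)ccc1O | intermediate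
21 | (S)-4-benzyl-2-oxazolidinone | O=C1N[C@@H](Cc2ccccc2)CO1 | starting material
22 | bromoacetyl bromide | O=C(Br)CBr | starting material
23 | N-lithio-(S)-4-benzyl-2-oxazolidinone (not isolated) | [Li]N1C(=O)OC[C@@H]1Cc1ccccc1 | intermediate
24 | (4S)-4-benzyl-3-(bromoacetyl)oxazolidin-2-one | O=C(CBr)N1C(=O)OC[C@@H]1Cc1ccccc1 | intermediate
25 | ring B aryloxyacetyl imide | COc1cc([C@@H]2OC[C@@H]3[C@H]2CO[C@H]3c2cc(OC)c(O[Si](C(C)C)(C(C)C)C(C)C)c(OC)c2)ccc1OCC(=O)N1C(=O)OC[C@@H]1Cc1ccccc1 | intermediate
26 | vanillin | COc1cc(C=O)ccc1O | starting material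
27 | 3-methoxy-4-(triisopropylsilyloxy)benzaldehyde | COc1cc(C=O)ccc1O[Si](C(C)C)(C(C)C)C(C)C | intermediate
28 | (2R,3R)-anti-aldol imide, O-trimethylsilyl ether | COc1cc([C@@H](O[Si](C)(C)C)[C@H](C(=O)N2C(=O)OC[C@@H]2Cc2ccccc2)Oc2ccc([C@@H]3OC[C@@H]4[C@H]3CO[C@H]4c3cc(OC)c(O[Si](C(C)C)(C(C)C)C(C)C)c(OC)c3)cc2OC)ccc1O[Si](C(C)C)(C(C)C)C(C)C | intermediate
29 | trisilylated target (7''R,8''S) | COc1cc([C@@H](O[Si](C)(C)C)[C@H](CO)Oc2ccc([C@@H]3OC[C@@H]4[C@H]3CO[C@H]4c3cc(OC)c(O[Si](C(C)C)(C(C)C)C(C)C)c(OC)c3)cc2OC)ccc1O[Si](C(C)C)(C(C)C)C(C)C | intermediate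
30 | target | COc1cc([C@@H](O)[C@H](CO)Oc2ccc([C@@H]3OC[C@@H]4[C@H]3CO[C@H]4c3cc(OC)c(O)c(OC)c3)cc2OC)ccc1O | target

Total step count: 17. Longest linear sequence: 14 (steps 1–5, 7–11, 13, 15–17).

Steps most likely to fail

**Step 5.**
- Process at risk: before the alkene can react, the activated amide may be attacked by the nucleophilic C2/C6 positions of ring S (a Friedel–Crafts-type closure). It may also lose allyl alcohol by β-elimination.
- Fallback: the cationic cyclisation is replaced by a neutral ketene cycloaddition to a preformed dihydrofuran. It sets out from 8 and comes back at 11.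
- LiAlH4 in THF should reduce the amide to 1-{(3R)-3-(allyloxy)-3-[3,5-dimethoxy-4-(triisopropylsilyloxy)phenyl]propyl}pyrrolidine F1.
- One equivalent of mCPBA at −20 °C should give the pyrrolidine N-oxide F2. On warming in toluene this should undergo Cope elimination to the (R)-allyl 1-arylallyl ether F3.
- Ring-closing metathesis with the second-generation Grubbs catalyst should close (2R)-2-[3,5-dimethoxy-4-(triisopropylsilyloxy)phenyl]-2,5-dihydrofuran F4.
- Dichloroketene (Cl3CCOCl, Zn–Cu, Et2O) should add to the face away from the aryl group. Its carbonyl carbon should bond to the alkene carbon next to C7', because both the bulky CCl2 end and the developing positive charge prefer the remote carbon. This gives the 7,7-dichlorocyclobutanone F5.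
- Zinc in acetic acid then removes both chlorine atoms to give 11.

**Step 7.**
- Process at risk: under base the strained ketone may self-condense, suffer ring opening, or lose the C7'–O bond by β-elimination through the C8' enolate. Reductive elimination from the palladium enolate may also be too slow to compete.
- Fallback: an electrophilic aryl group is transferred to a preformed enol ether, without base and without palladium. It sets out from 11 (and 13) and comes back at 14.
- LDA/Me3SiCl at −78 °C should convert 11 into the C9'–C7 trimethylsilyl enol ether F6.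
- Separately, bromine–lithium exchange of 13 with n-BuLi and B(OMe)3 should give 4-(benzyloxy)-3-methoxyphenylboronic acid F7.
- Treating F7 with MesI(OAc)2/BF3·OEt2 and then NaOTf should give [4-(benzyloxy)-3-methoxyphenyl](mesityl)iodonium triflate F8.
- Cu(OTf)2-catalysed reaction of F6 with F8 in CH2Cl2 should transfer the less hindered aryl group to C7. A short treatment with Et3N should settle it on the exo face, giving 14.

**Step 8.**
- Process at risk: the ring-fusion carbon C8' may migrate in competition with C7, or the peracid may attack the electron-rich rings.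
- Fallback: a photochemical ring expansion that uses no oxidant and selects the bond by radical stability. It sets out from 14 and comes back at 19, bypassing 16 and 17.
- Irradiation of 14 in methanol through Pyrex (about 300–350 nm) should cause Norrish α-cleavage of the C9'–C7 bond on the benzylic side.
- The acyl oxygen should then reclose onto C7 to give an oxacarbene, and methanol should trap it. The product is the ring-expanded 4-methoxy-3,7-dioxabicyclo[3.3.0]octane methyl acetal F9.
- Et3SiH/BF3·OEt2 under the conditions of step 10 should then reduce F9 to 19.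

Further compounds
F1 | step 5 | 1-{(3R)-3-(allyloxy)-3-[3,5-dimethoxy-4-(triisopropylsilyloxy)phenyl]propyl}pyrrolidine | C=CCO[C@H](CCN1CCCC1)c1cc(OC)c(O[Si](C(C)C)(C(C)C)C(C)C)c(OC)c1
F2 | step 5 | pyrrolidine N-oxide of F1 | C=CCO[C@H](CC[N+]1([O-])CCCC1)c1cc(OC)c(O[Si](C(C)C)(C(C)C)C(C)C)c(OC)c1
F3 | step 5 | (R)-allyl 1-arylallyl ether, {4-[(1R)-1-(allyloxy)allyl]-2,6-dimethoxyphenoxy}triisopropylsilane | C=CCO[C@H](C=C)c1cc(OC)c(O[Si](C(C)C)(C(C)C)C(C)C)c(OC)c1
F4 | step 5 | (2R)-2-[3,5-dimethoxy-4-(triisopropylsilyloxy)phenyl]-2,5-dihydrofuran | O1CC=C[C@@H]1c1cc(OC)c(O[Si](C(C)C)(C(C)C)C(C)C)c(OC)c1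
F5 | step 5 | (1S,4R,5R)-7,7-dichloro-4-[3,5-dimethoxy-4-(triisopropylsilyloxy)phenyl]-3-oxabicyclo[3.2.0]heptan-6-one | ClC1(Cl)C(=O)[C@@H]2[C@H]1CO[C@H]2c1cc(OC)c(O[Si](C(C)C)(C(C)C)C(C)C)c(OC)c1
F6 | step 7 | trimethylsilyl enol ether of 11 (6-trimethylsilyloxy-3-oxabicyclo[3.2.0]hept-6-ene) | C1=C(O[Si](C)(C)C)[C@@H]2[C@H]1CO[C@H]2c1cc(OC)c(O[Si](C(C)C)(C(C)C)C(C)C)c(OC)c1
F7 | step 7 | 4-(benzyloxy)-3-methoxyphenylboronic acid | COc1cc(B(O)O)ccc1OCc1ccccc1
F8 | step 7 | [4-(benzyloxy)-3-methoxyphenyl](mesityl)iodonium triflate | COc1cc([I+]c2c(C)cc(C)cc2C)ccc1OCc1ccccc1.[O-]S(=O)(=O)C(F)(F)F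
F9 | step 8 | 2-[4-(benzyloxy)-3-methoxyphenyl]-4-methoxy-6-[3,5-dimethoxy-4-(triisopropylsilyloxy)phenyl]-3,7-dioxabicyclo[3.3.0]octane (methyl acetal, both anomers) | COc1cc([C@@H]2OC(OC)[C@@H]3[C@H]2CO[C@H]3c2cc(OC)c(O[Si](C(C)C)(C(C)C)C(C)C)c(OC)c2)ccc1OCc1ccccc1
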